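**Retrosynthetic overview** (open-chain compounds are numbered C1 = CO2H to C12 = CHPh)
1. Target 20 ⇐ type 1 intramolecular Diels–Alder reaction of the unprotected seco-acid 19 (all-E triene plus E-enoic acid). Bonds C3–C7 and C2–C10 form together, so the cyclohexene and cyclopentanone rings close in the same, last step.
2. 19 ⇐ oxidation of the C5 carbinol 18 in the same flask, with no protecting group on ketone or acid.
3. 18 ⇐ C4–C5 bond by an auxiliary-controlled vinylogous Mukaiyama aldol of trienal 10 with silyl N,O-acetal 15 (from 2-ethylhex-2-enoic acid), then auxiliary removal.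
4. 10 ⇐ (S)-Roche ester 1 (source of C6) by two formyl-ylide Wittig reactions and one benzylphosphonate olefination.

Assumption: the vinylketene silyl N,O-acetal reacts at its γ-carbon on the face opposite the isopropyl group, so the (R)-auxiliary is taken to give the (4R) centre; if the sense is the reverse, the (S)-auxiliary is used and nothing else changes.

**Step 1**
Reactants: 1 methyl (S)-3-hydroxy-2-methylpropanoate
Product: 2 methyl (S)-2-methyl-3-(triethylsilyloxy)propanoate
Conditions: Et3SiCl, imidazole, CH2Cl2, 0 °C to rt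
Reagents that add atoms: chlorotriethylsilane, CC[Si](CC)(CC)Cl
Why: Routine silyl ether formation masks the future C5 oxygen as a triethylsilyl ether that can later be oxidised directly; the stereocentre is not touched.

**Step 2**
Reactants: 2 methyl (S)-2-methyl-3-(triethylsilyloxy)propanoate
Product: 3 (S)-2-methyl-3-(triethylsilyloxy)propanal
Conditions: iBu2AlH (1.1 equiv), CH2Cl2, −78 °C; aq. KNaC4H4O6 (potassium sodium tartrate) work-up
Reagents that add atoms: none
Why: Partial ester reduction stops at the tetrahedral aluminium hemiacetal at −78 °C, which releases the α-chiral aldehyde on work-up without epimerisation.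

**Step 3**
Reactants: 3 (S)-2-methyl-3-(triethylsilyloxy)propanal, 4 2-(triphenylphosphoranylidene)butanal
Product: 5 (2E,4R)-2-ethyl-4-methyl-5-(triethylsilyloxy)pent-2-enal
Conditions: PhMe, 90 °C
Reagents that add atoms: none
Why: Wittig olefination with the formyl-stabilised ylide gives the (E)-trisubstituted enal under thermodynamic control, and the neutral conditions leave the allylic stereocentre (now R by priority change only) intact.

**Step 4**
Reactants: 5 (2E,4R)-2-ethyl-4-methyl-5-(triethylsilyloxy)pent-2-enal, 4 2-(triphenylphosphoranylidene)butanal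
Product: 6 (2E,4E,6R)-2,4-diethyl-6-methyl-7-(triethylsilyloxy)hepta-2,4-dienal
Conditions: PhMe, 110 °C
Reagents that add atoms: none
Why: A second Wittig olefination with the same stabilised ylide extends the enal to the (E,E)-dienal; the less electrophilic enal needs the higher temperature, and selectivity is again thermodynamic.

**Step 5**
Reactants: 6 (2E,4E,6R)-2,4-diethyl-6-methyl-7-(triethylsilyloxy)hepta-2,4-dienal, 7 diethyl benzylphosphonate
Product: 8 triethyl{[(2R,3E,5E,7E)-4,6-diethyl-2-methyl-8-phenylocta-3,5,7-trien-1-yl]oxy}silane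
Conditions: KOtBu, THF, 0 °C to rt
Reagents that add atoms: none
Why: Horner–Wadsworth–Emmons olefination with the benzylphosphonate anion gives the (E)-styrene and completes the all-E triene; the dienal has no α-hydrogen to lose.

**Step 6**
Reactants: 8 triethyl{[(2R,3E,5E,7E)-4,6-diethyl-2-methyl-8-phenylocta-3,5,7-trien-1-yl]oxy}silane
Product: 10 (2R,3E,5E,7E)-4,6-diethyl-2-methyl-8-phenylocta-3,5,7-trienal, via alkoxysulfonium chloride 9 (not isolated)
Conditions: (COCl)2, DMSO, CH2Cl2, −78 to −40 °C; then iPr2NEt, −78 to 0 °C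
Reagents that add atoms: none
Why: Direct Swern oxidation of a primary triethylsilyl ether: the ether oxygen attacks chlorodimethylsulfonium chloride, Et3SiCl is lost, and the alkoxysulfonium salt collapses with the hindered amine to the aldehyde, cold enough to keep the α-stereocentre.

**Step 7**
Reactants: 11 (E)-2-ethylhex-2-enoic acid, 12 (R)-4-isopropyloxazolidin-2-one
Product: 14 (R)-3-[(E)-2-ethylhex-2-enoyl]-4-isopropyloxazolidin-2-one, via mixed pivalic anhydride 13 (not isolated)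
Conditions: t-BuCOCl, Et3N, THF, −20 °C; then LiCl, 12, −20 °C to rt
Reagents that add atoms: none
Why: N-Acylation of the oxazolidinone through the mixed anhydride (LiCl/Et3N protocol) occurs at the less hindered enoyl carbonyl and avoids a separate acid chloride.

**Step 8**
Reactants: 14 (R)-3-[(E)-2-ethylhex-2-enoyl]-4-isopropyloxazolidin-2-one
Product: 15 (R)-3-[(1E,3E)-1-(tert-butyldimethylsilyloxy)-2-ethylhexa-1,3-dien-1-yl]-4-isopropyloxazolidin-2-one
Conditions: NaN(SiMe3)2, t-BuMe2SiCl, THF, −78 °C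
Reagents that add atoms: tert-butylchlorodimethylsilane, CC(C)(C)[Si](C)(C)Cl
Why: γ-Deprotonation and O-silylation give the (1E,3E) vinylketene silyl N,O-acetal, in which A(1,3) strain turns the oxazolidinone perpendicular to the diene so that its isopropyl group covers one face.

**Step 9**
Reactants: 10 (2R,3E,5E,7E)-4,6-diethyl-2-methyl-8-phenylocta-3,5,7-trienal, 15 (R)-3-[(1E,3E)-1-(tert-butyldimethylsilyloxy)-2-ethylhexa-1,3-dien-1-yl]-4-isopropyloxazolidin-2-one
Product: 16 (R)-3-[(2E,4R,5S,6R,7E,9E,11E)-2,4,8,10-tetraethyl-5-hydroxy-6-methyl-12-phenyldodeca-2,7,9,11-tetraenoyl]-4-isopropyloxazolidin-2-one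
Conditions: TiCl4, CH2Cl2, −78 °C; H2O quench at −78 °C
Reagents that add atoms: none
Why: Kobayashi-type vinylogous Mukaiyama aldol: the TiCl4-bound aldehyde is attacked by the γ-carbon on the face opposite the isopropyl group (sets C4 as R), the open transition state gives the 4,5-anti carbinol, which here matches the Felkin preference of the aldehyde (5,6-syn), and the (E)-enoyl unit is regenerated; C5 is erased later.

**Step 10**
Reactants: 16 (R)-3-[(2E,4R,5S,6R,7E,9E,11E)-2,4,8,10-tetraethyl-5-hydroxy-6-methyl-12-phenyldodeca-2,7,9,11-tetraenoyl]-4-isopropyloxazolidin-2-one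
Product: 18 (2E,4R,5S,6R,7E,9E,11E)-2,4,8,10-tetraethyl-5-hydroxy-6-methyl-12-phenyldodeca-2,7,9,11-tetraenoic acid, via peroxy acid 17 (not isolated)
Conditions: LiOH, H2O2, THF/H2O, 0 °C; then Na2SO3; then 1 M HCl to pH 3
Reagents that add atoms: hydrogen peroxide, OO
Why: Hydroperoxide cleaves the imide at the exocyclic carbonyl and sulfite reduces the peracid, so the auxiliary is removed while the acyl group is still unhindered; no stereocentre is involved and the (E)-acid cannot lactonise.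

**Step 11**
Reactants: 18 (2E,4R,5S,6R,7E,9E,11E)-2,4,8,10-tetraethyl-5-hydroxy-6-methyl-12-phenyldodeca-2,7,9,11-tetraenoic acid
Product: 20 (1R,3R,3aS,4S,5R,7aS)-3,4,5,7-tetraethyl-1-methyl-2-oxo-5-[(E)-2-phenylethenyl]-2,3,3a,4,5,7a-hexahydro-1H-indene-4-carboxylic acid (spiculoic acid A), via keto acid 19 (not isolated)
Conditions: Dess–Martin periodinane (1.1 equiv), CH2Cl2, 0 °C to rt; then PhMe, BHT (cat.), 80 °C, 0.01 M
Reagents that add atoms: none
Why: Dess–Martin oxidation gives the free β,γ-unsaturated keto acid (the presumed biosynthetic seco-acid), which on warming undergoes the type 1 intramolecular Diels–Alder reaction through the trans-fused transition state with the carboxyl group endo; C4–H and C6–H each lie in the plane of the adjacent alkene to avoid A(1,3) strain with the C2 and C8 ethyl groups, so the two tether stereocentres jointly fix both π-faces and set indene C3a, C4, C5 and C7a in one step, while the base-free medium protects the two α-centres until cyclisation removes both β,γ-alkenes.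

**Compound list**
1 | methyl (S)-3-hydroxy-2-methylpropanoate | COC(=O)[C@@H](C)CO | starting material
2 | methyl (S)-2-methyl-3-(triethylsilyloxy)propanoate | COC(=O)[C@@H](C)CO[Si](CC)(CC)CC | intermediate
3 | (S)-2-methyl-3-(triethylsilyloxy)propanal | O=C[C@@H](C)CO[Si](CC)(CC)CC | intermediate
4 | 2-(triphenylphosphoranylidene)butanal | CCC(C=O)=P(c1ccccc1)(c1ccccc1)c1ccccc1 | starting material
5 | (2E,4R)-2-ethyl-4-methyl-5-(triethylsilyloxy)pent-2-enal | O=C/C(CC)=C/[C@@H](C)CO[Si](CC)(CC)CC | intermediate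
6 | (2E,4E,6R)-2,4-diethyl-6-methyl-7-(triethylsilyloxy)hepta-2,4-dienal | O=C/C(CC)=C/C(CC)=C/[C@@H](C)CO[Si](CC)(CC)CC | intermediate
7 | diethyl benzylphosphonate | CCOP(=O)(Cc1ccccc1)OCC | starting material
8 | triethyl{[(2R,3E,5E,7E)-4,6-diethyl-2-methyl-8-phenylocta-3,5,7-trien-1-yl]oxy}silane | c1ccccc1/C=C/C(CC)=C/C(CC)=C/[C@@H](C)CO[Si](CC)(CC)CC | intermediate
9 | {[(2R,3E,5E,7E)-4,6-diethyl-2-methyl-8-phenylocta-3,5,7-trien-1-yl]oxy}dimethylsulfonium chloride | c1ccccc1/C=C/C(CC)=C/C(CC)=C/[C@@H](C)CO[S+](C)C.[Cl-] | intermediate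
10 | (2R,3E,5E,7E)-4,6-diethyl-2-methyl-8-phenylocta-3,5,7-trienal | c1ccccc1/C=C/C(CC)=C/C(CC)=C/[C@@H](C)C=O | intermediate
11 | (E)-2-ethylhex-2-enoic acid | OC(=O)/C(CC)=C/CCC | starting material
12 | (R)-4-isopropyloxazolidin-2-one | O=C1N[C@H](C(C)C)CO1 | starting material
13 | (E)-2-ethylhex-2-enoic pivalic anhydride | CC(C)(C)C(=O)OC(=O)/C(CC)=C/CCC | intermediate
14 | (R)-3-[(E)-2-ethylhex-2-enoyl]-4-isopropyloxazolidin-2-one | O=C(/C(CC)=C/CCC)N1[C@H](C(C)C)COC1=O | intermediate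
15 | (R)-3-[(1E,3E)-1-(tert-butyldimethylsilyloxy)-2-ethylhexa-1,3-dien-1-yl]-4-isopropyloxazolidin-2-one | CC/C=C/C(CC)=C(/O[Si](C)(C)C(C)(C)C)N1[C@H](C(C)C)COC1=O | intermediate
16 | (R)-3-[(2E,4R,5S,6R,7E,9E,11E)-2,4,8,10-tetraethyl-5-hydroxy-6-methyl-12-phenyldodeca-2,7,9,11-tetraenoyl]-4-isopropyloxazolidin-2-one | O=C(/C(CC)=C/[C@@H](CC)[C@@H](O)[C@H](C)/C=C(CC)/C=C(CC)/C=C/c1ccccc1)N1[C@H](C(C)C)COC1=O | intermediate
17 | (2E,4R,5S,6R,7E,9E,11E)-2,4,8,10-tetraethyl-5-hydroxy-6-methyl-12-phenyldodeca-2,7,9,11-tetraeneperoxoic acid | OOC(=O)/C(CC)=C/[C@@H](CC)[C@@H](O)[C@H](C)/C=C(CC)/C=C(CC)/C=C/c1ccccc1 | intermediate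
18 | (2E,4R,5S,6R,7E,9E,11E)-2,4,8,10-tetraethyl-5-hydroxy-6-methyl-12-phenyldodeca-2,7,9,11-tetraenoic acid | OC(=O)/C(CC)=C/[C@@H](CC)[C@@H](O)[C@H](C)/C=C(CC)/C=C(CC)/C=C/c1ccccc1 | intermediate
19 | (2E,4R,6R,7E,9E,11E)-2,4,8,10-tetraethyl-6-methyl-5-oxo-12-phenyldodeca-2,7,9,11-tetraenoic acid | OC(=O)/C(CC)=C/[C@@H](CC)C(=O)[C@H](C)/C=C(CC)/C=C(CC)/C=C/c1ccccc1 | intermediate
20 | (1R,3R,3aS,4S,5R,7aS)-3,4,5,7-tetraethyl-1-methyl-2-oxo-5-[(E)-2-phenylethenyl]-2,3,3a,4,5,7a-hexahydro-1H-indene-4-carboxylic acid | CCC1=C[C@](/C=C/c2ccccc2)(CC)[C@@](CC)(C(=O)O)[C@H]2[C@H]1[C@@H](C)C(=O)[C@@H]2CC | target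

**Step count**
Total: 11 steps. Longest linear sequence: 9 steps (1 to 6, then 9, 10, 11); steps 7 and 8 form the side branch.

**Three steps most likely to fail**

Step 11 (oxidation and cycloaddition in one flask). Keto acid 19 has two enolisable α-stereocentres flanked by β,γ-alkenes, so epimerisation or conjugation could outrun the cycloaddition. The fallback sets out from 18 and returns at 20. The cycloaddition is moved to the alcohol oxidation level, where C4 and C6 cannot enolise: 18 is heated alone (PhMe, BHT, 110 °C) to give (1R,2S,3R,3aS,4S,5R,7aS)-3,4,5,7-tetraethyl-2-hydroxy-1-methyl-5-[(E)-2-phenylethenyl]-2,3,3a,4,5,7a-hexahydro-1H-indene-4-carboxylic acid F1. Its secondary alcohol is then oxidised with Dess–Martin periodinane to 20.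

Step 9 (vinylogous aldol). Aldehyde 10 is α-chiral and β,γ-unsaturated and carries an acid-sensitive triene, and the diethyl version of the acetal is untested. The fallback sets out from 15 and returns at 16; the aldol is run before the triene exists.
- Commercial methyl (R)-3-hydroxy-2-methylpropanoate is silylated as in step 1 to methyl (R)-2-methyl-3-(triethylsilyloxy)propanoate F2 and reduced as in step 2 to (R)-2-methyl-3-(triethylsilyloxy)propanal F3. The enantiomeric series is needed because the formyl carbon now becomes C5 and the silyloxymethyl carbon C7.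
- 15 and F3 (TiCl4, CH2Cl2, −78 °C) give the hydroxy imide F4.
- t-BuMe2SiOTf and 2,6-lutidine give the bis-silyl ether F5.
- Direct Swern oxidation of the primary triethylsilyl ether gives the aldehyde F6.
- Wittig reaction with 4 gives the enal F7, and a second one gives the dienal F8.
- Olefination with 7 (KOtBu) gives the silyl-protected tetraenoyl imide F9, and HF·pyridine frees the C5 hydroxyl to give 16.

Step 10 (auxiliary cleavage). The α-ethyl enoyl imide is hindered, so hydroperoxide may open the oxazolidinone ring instead; the tetraene imide may also cyclise first and trap the auxiliary on a quaternary carbon. The fallback sets out from 16 and returns at 20. The auxiliary is removed reductively and the carboxyl group is made last. NaBH4 (THF/H2O, 0 °C) gives the diol F10 and releases 12. Dess–Martin periodinane (2.5 equiv) oxidises both alcohols to the keto enal F11, which is a stronger dienophile and cyclises at 40 °C to the keto aldehyde F12. Pinnick oxidation (NaClO2, NaH2PO4, 2-methylbut-2-ene, t-BuOH/H2O) then gives 20.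

**Further compounds**
F1 | step 11 | (1R,2S,3R,3aS,4S,5R,7aS)-3,4,5,7-tetraethyl-2-hydroxy-1-methyl-5-[(E)-2-phenylethenyl]-2,3,3a,4,5,7a-hexahydro-1H-indene-4-carboxylic acid | CCC1=C[C@](/C=C/c2ccccc2)(CC)[C@@](CC)(C(=O)O)[C@H]2[C@H]1[C@@H](C)[C@H](O)[C@@H]2CC
F2 | step 9 | methyl (R)-2-methyl-3-(triethylsilyloxy)propanoate | COC(=O)[C@H](C)CO[Si](CC)(CC)CC
F3 | step 9 | (R)-2-methyl-3-(triethylsilyloxy)propanal | O=C[C@H](C)CO[Si](CC)(CC)CC
F4 | step 9 | (R)-3-[(2E,4R,5R,6R)-2,4-diethyl-5-hydroxy-6-methyl-7-(triethylsilyloxy)hept-2-enoyl]-4-isopropyloxazolidin-2-one | O=C(/C(CC)=C/[C@@H](CC)[C@@H](O)[C@H](C)CO[Si](CC)(CC)CC)N1[C@H](C(C)C)COC1=O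
F5 | step 9 | (R)-3-[(2E,4R,5R,6R)-5-(tert-butyldimethylsilyloxy)-2,4-diethyl-6-methyl-7-(triethylsilyloxy)hept-2-enoyl]-4-isopropyloxazolidin-2-one | O=C(/C(CC)=C/[C@@H](CC)[C@@H](O[Si](C)(C)C(C)(C)C)[C@H](C)CO[Si](CC)(CC)CC)N1[C@H](C(C)C)COC1=O
F6 | step 9 | (R)-3-[(2E,4R,5R,6S)-5-(tert-butyldimethylsilyloxy)-2,4-diethyl-6-methyl-7-oxohept-2-enoyl]-4-isopropyloxazolidin-2-one | O=C(/C(CC)=C/[C@@H](CC)[C@@H](O[Si](C)(C)C(C)(C)C)[C@H](C)C=O)N1[C@H](C(C)C)COC1=O
F7 | step 9 | (R)-3-[(2E,4R,5S,6R,7E)-5-(tert-butyldimethylsilyloxy)-2,4,8-triethyl-6-methyl-9-oxonona-2,7-dienoyl]-4-isopropyloxazolidin-2-one | O=C(/C(CC)=C/[C@@H](CC)[C@@H](O[Si](C)(C)C(C)(C)C)[C@H](C)/C=C(CC)/C=O)N1[C@H](C(C)C)COC1=O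
F8 | step 9 | (R)-3-[(2E,4R,5S,6R,7E,9E)-5-(tert-butyldimethylsilyloxy)-2,4,8,10-tetraethyl-6-methyl-11-oxoundeca-2,7,9-trienoyl]-4-isopropyloxazolidin-2-one | O=C(/C(CC)=C/[C@@H](CC)[C@@H](O[Si](C)(C)C(C)(C)C)[C@H](C)/C=C(CC)/C=C(CC)/C=O)N1[C@H](C(C)C)COC1=O
F9 | step 9 | (R)-3-[(2E,4R,5S,6R,7E,9E,11E)-5-(tert-butyldimethylsilyloxy)-2,4,8,10-tetraethyl-6-methyl-12-phenyldodeca-2,7,9,11-tetraenoyl]-4-isopropyloxazolidin-2-one | O=C(/C(CC)=C/[C@@H](CC)[C@@H](O[Si](C)(C)C(C)(C)C)[C@H](C)/C=C(CC)/C=C(CC)/C=C/c1ccccc1)N1[C@H](C(C)C)COC1=O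
F10 | step 10 | (2E,4R,5S,6R,7E,9E,11E)-2,4,8,10-tetraethyl-6-methyl-12-phenyldodeca-2,7,9,11-tetraene-1,5-diol | OC/C(CC)=C/[C@@H](CC)[C@@H](O)[C@H](C)/C=C(CC)/C=C(CC)/C=C/c1ccccc1
F11 | step 10 | (2E,4R,6R,7E,9E,11E)-2,4,8,10-tetraethyl-6-methyl-5-oxo-12-phenyldodeca-2,7,9,11-tetraenal | O=C/C(CC)=C/[C@@H](CC)C(=O)[C@H](C)/C=C(CC)/C=C(CC)/C=C/c1ccccc1
F12 | step 10 | (1R,3R,3aS,4S,5R,7aS)-3,4,5,7-tetraethyl-1-methyl-2-oxo-5-[(E)-2-phenylethenyl]-2,3,3a,4,5,7a-hexahydro-1H-indene-4-carbaldehyde | CCC1=C[C@](/C=C/c2ccccc2)(CC)[C@@](CC)(C=O)[C@H]2[C@H]1[C@@H](C)C(=O)[C@@H]2CC
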